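## The problem

CNP0302656.1 (22) is a hexahydroinden-2-one. Ring A is a cyclopentanone, C1(Et)–C2(=O)–C3(Me)–C4–C5, trans-fused along C4–C5 to ring B, a cyclohexene, C4–C5–C6(Me)=C7–C8–C9. This numbering is used for every intermediate. Ring B carries two adjacent quaternary carbons: C8 (ethyl, (E)-styryl) and C9 (ethyl, carboxyl). The two ethyl groups lie on one face (α) and the styryl and carboxyl groups on the other (β). C9 is further flanked by the ring-fusion carbon C4, whose hydrogen is β. Of the six stereocentres only C8, C9 and C4 are fixed once made. C1 and C3 lie α to the C2 ketone, and C5 becomes α to a carbonyl whenever C6 is a ketone, so these three can be left to equilibrate against C4. C8 and C9 can be controlled as a pair, because their cis carboxyl and styryl carbons can both come from one cyclic anhydride; C4 must then be set against C9 by a facial selection. The (E)-styryl group and the C6=C7 alkene exclude late hydrogenation and strong acid, and the carboxyl group on a quaternary carbon between two crowded neighbours will not be freed by ordinary saponification. The feature that is exploited: with C6 written as a ketone, C2 and C6 are the carbonyls of a 1,4-diketone whose central bond is C1–C5. Ring A can therefore be closed by joining the α-carbons of two ketones, and every centre made or touched in that event is epimerisable.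

## Retrosynthesis

**C6–CH3 and the acid (22 ⇒ 21 ⇒ 20 ⇒ 18).** The acid is carried as methyl ester 21. The C6 methyl group and the C6=C7 alkene are traced through enol triflate 20 to the C6 ketone of diketone 18. This cut turns C6 into a carbonyl, which makes C5 epimerisable and exposes the 1,4-diketone. It asks that only the C6 ketone of 18 be enolised and only toward C7 (the single α-methylene of 18), and that the ester later be cleaved at its methyl carbon.

**C1–C5 (18 ⇒ 16), the key cut.** Cutting the central bond of the 1,4-diketone gives the monocyclic bis(silyl enol ether) 16. The neighbouring cut C3–C4 would be a 5-endo Michael closure that sets the non-epimerisable C4 in the ring-forming event. C1–C5 instead joins two carbons that can both be corrected afterwards. The precursor has one ring and two controlled stereocentres fewer. The forward reaction must oxidise an enol ether in the presence of the styrene and close a five-membered ring between two substituted carbons.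

**C3–C4 (16 ⇒ 14 ⇒ 11 + 13).** The side-chain enol ether of 16 comes from kinetic enolisation of ketone 14 at the C1 methylene. The C3–C4 bond of 14 is cut as a Mukaiyama–Michael addition of enol ether 13 to enone 11. This gives the ring enol ether with the C5=C6 regiochemistry directly, which enolisation of a C6 ketone (C5 versus C7) could not guarantee. Enone 11 is six carbons and two stereocentres simpler. Enol ether 13 comes from vinyl ketone 12, because hexan-3-one cannot be enolised toward one side. The forward step must bring the nucleophile to the α face of C4, next to C9.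

**The styryl C=C (11 ⇒ 10 ⇒ 9 ⇒ 8).** The alkene is cut to a benzylidene ylide and the C8 aldehyde, which is held as lactol 9. Allylic alcohol 10 is the oxidation-state neighbour of 11. Lactone 8 stores the C8 acyl carbon and the C6 oxygen in one ring, so a single partial reduction releases both. The forward steps must reduce a bridged lactone beside a hindered ester and olefinate a neopentyl aldehyde with E geometry.

**C6–O and the C4=C5 unsaturation (8 ⇒ 7 ⇒ 6).** Iodolactonisation and dehydroiodination convert the symmetric alkene of hemiester 6 into the enone pattern. The C8 carboxyl can reach only C6, so oxygen arrives at C6 and the alkene ends at C4=C5. An allylic oxidation could not choose between C4 and C7, and a siloxydiene cycloaddition that delivers the C6 ketone directly would destroy the mirror symmetry needed in the next cut.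

**One ester C–O (6 ⇒ 5).** Enantioselective methanolysis of meso anhydride 5 sets C8 and C9 absolutely and decides which carboxyl becomes the acid. The precursor is achiral.

**C4–C9 and C7–C8 (5 ⇒ 3 + 4), then 3 ⇒ 1.** A Diels–Alder reaction of anhydride 3 with diene 4 makes both quaternary carbons at once. The cyclic dienophile guarantees cis ethyl groups. Anhydride 3 is the double carboxylation product of alkyne 1.

## Roads not taken

Alternative 1: cobalt-mediated [2+2+1] cyclocarbonylation (Pauson–Khand) of dienyne A2 to bicyclic enone A1.
- **Cut:** C4–C5, C1–C2 and C2–C3, removing both rings at once.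
- **Forward step:** the C3≡C4 alkyne, the (E)-C5=C1 alkene and carbon monoxide combine.
- **Merits:** three C–C bonds and two rings form in one step. The alkene geometry fixes the C1/C5 relationship without equilibration, so on bond economy and on C1/C5 this road is better than the chosen one.
- **Weak points:** A2 needs the vicinal quaternary pair C8/C9 built enantioselectively in an open chain, so the hardest part of the target is moved upstream rather than solved. The alkene is internal and part of a conjugated diene, the alkyne is internal, and the tether closes a six-membered ring; each of these slows or diverts the cycloaddition. A1 still holds a C3=C4 double bond, so the non-epimerisable C4 hydrogen must be delivered to the β face of a tetrasubstituted enone next to C9.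
- **Comparison:** the chosen plan sets against the bond economy a trivial source of C8/C9 (a cyclic dienophile), an absolute-configuration step on a meso compound, and a ring closure whose new centres can be corrected. Both roads must set C4 by a facial choice beside C9.

Alternative 2: [4+2] cycloaddition of the ring-A siloxydiene A4 with dienophile 3 to cycloadduct A3.
- **Cut:** C4–C9 and C7–C8.
- **Merits:** this is the most convergent plan. Ring B, both quaternary carbons and C4 arise together, and the enol ether of A3 leaves C5 for later protonation. In step count and in forming the crowded C4–C9 bond directly it is better than the chosen plan.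
- **Weak points:** a tetrasubstituted dienophile must bond to a diene terminus (C4) that is a ring carbon flanked by C3. In A4 the ring carbon C3 is the outward substituent at C4, so the usual endo mode would place it cis to the anhydride; the target needs the exo mode. Facial control must come from C1 and C3 of an enantiopure ring A. The two anhydride carbonyls of A3 must then be told apart with no symmetry or neighbouring group to help.
- **Comparison:** the chosen plan uses an unhindered diene, has no endo/exo question, and solves carboxyl differentiation and absolute configuration in one desymmetrisation plus an iodolactonisation. It pays with a longer sequence and a separate conjugate addition for C4.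

Alternative 3: Dowd–Beckwith ring expansion of the bromomethyl β-keto ester A6 to ring-expanded ketone A5.
- **Cut:** C6–C7, with ring B shrunk to a cyclopentanone on a cis-fused bicyclo[3.3.0]octane.
- **Forward step:** a tin hydride radical chain; the primary radical adds to the C6 carbonyl and the alkoxy radical fragments.
- **Merits:** the cis-fused diquinane is the natural fusion of two five-membered rings, the chain reaction is dependable for this substrate class, and C6 arrives as a ketone. The ring-forming step itself is more predictable than an electrolysis on a crowded substrate.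
- **Weak points:** A5 has C8 only as a tertiary ester-bearing carbon. The ethyl group must still be added by enolate alkylation beside quaternary C9 with facial control, and the methyl ester must become styryl while the tert-butyl ester survives. A6 contains four contiguous stereocentres including C9 and needs a long synthesis of its own.
- **Comparison:** the chosen plan has both quaternary centres in place before any ring-A chemistry and is shorter; it accepts the less certain ring closure.

Key step: step 12

Assumption: 14, 15 and 16 are drawn as one C3 epimer and one enol ether geometry although mixtures at C3 and at C1=C2 are expected; these mixtures are carried on because both elements are erased or equilibrated in step 12.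

Step 1
Reactants: 1 hex-3-yne
Product: 3 2,3-diethylmaleic anhydride, via 2,3-diethylmaleic acid 2 (not isolated)
Conditions: CO2 (1 atm), NiBr2(2,2'-bipyridine) (10 mol%), Zn powder, MgBr2, DMF, rt; then aq. HCl
Reagents that add atoms: carbon dioxide, O=C=O
Why: Nickel-catalysed reductive double carboxylation of an internal alkyne (oxanickelacycle from alkyne and CO2, reduction by zinc, second CO2 insertion) should give the cis-dicarboxylate; a dialkylmaleic acid closes to its anhydride on acidification.

Step 2
Reactants: 3 2,3-diethylmaleic anhydride; 4 buta-1,3-diene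
Product: 5 cis-3a,7a-diethyl-3a,4,7,7a-tetrahydro-2-benzofuran-1,3-dione (meso)
Conditions: 4 (excess), hydroquinone (cat.), toluene, sealed vessel, 170 °C
Reagents that add atoms: none
Why: Diels–Alder reaction of a dialkylmaleic anhydride with an unhindered diene; suprafacial addition to the cyclic dienophile fixes the two ethyl groups cis at C8 and C9, and the adduct is meso.

Step 3
Reactants: 5 cis-3a,7a-diethyl-3a,4,7,7a-tetrahydro-2-benzofuran-1,3-dione
Product: 6 (1S,2R)-1,2-diethyl-2-(methoxycarbonyl)cyclohex-4-ene-1-carboxylic acid (acid on C8, methyl ester on C9)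
Conditions: quinine or quinidine (1.1 equiv; the pseudoenantiomer that leads to 6), MeOH (3 equiv), toluene, −40 °C; cold aq. HCl work-up, alkaloid recovered
Reagents that add atoms: methanol, CO
Why: Cinchona alkaloid-mediated desymmetrising methanolysis of a meso anhydride (general-base delivery of methanol to one of the enantiotopic carbonyls) sets C8 and C9 absolutely and differentiates the two carboxyl carbons; the sense of induction is to be assigned by correlation at 6 or 7.

Step 4
Reactants: 6 (1S,2R)-1,2-diethyl-2-(methoxycarbonyl)cyclohex-4-ene-1-carboxylic acid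
Product: 7 methyl 1,2-diethyl-4-iodo-7-oxo-6-oxabicyclo[3.2.1]octane-2-carboxylate (lactone from the C8 carboxyl to C6 on the β face, iodine at C5 α)
Conditions: I2, KI, NaHCO3, H2O/CH2Cl2, 0 °C to rt, dark
Reagents that add atoms: iodine, II
Why: Iodolactonisation: the C8 carboxylate can reach only C6 in a five-membered lactone and opens the iodonium ion anti, so the C6–O bond is β and the C5–I bond α; the hindered ester does not compete.

Step 5
Reactants: 7 methyl 1,2-diethyl-4-iodo-7-oxo-6-oxabicyclo[3.2.1]octane-2-carboxylate
Product: 8 methyl 1,2-diethyl-7-oxo-6-oxabicyclo[3.2.1]oct-3-ene-2-carboxylate (C4=C5 alkene, C6–O β)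
Conditions: DBU, toluene, 100 °C
Reagents that add atoms: none
Why: E2 dehydroiodination: the axial C5 iodide has its only anti-periplanar hydrogen at C4, so the alkene should form at C4=C5 and leave the allylic lactone intact.

Step 6
Reactants: 8 methyl 1,2-diethyl-7-oxo-6-oxabicyclo[3.2.1]oct-3-ene-2-carboxylate
Product: 9 methyl 1,2-diethyl-7-hydroxy-6-oxabicyclo[3.2.1]oct-3-ene-2-carboxylate (lactol, anomer mixture)
Conditions: i-Bu2AlH (1.1 equiv), CH2Cl2, −78 °C; aq. potassium sodium tartrate
Reagents that add atoms: none
Why: Partial reduction of a lactone to the lactol; the strained bridged γ-lactone should react faster than the methyl ester, whose carbonyl sits on C9 between two fully substituted carbons.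

Step 7
Reactants: 9 methyl 1,2-diethyl-7-hydroxy-6-oxabicyclo[3.2.1]oct-3-ene-2-carboxylate
Product: 10 methyl (1R,4R,6R)-1,6-diethyl-4-hydroxy-6-[(E)-2-phenylethenyl]cyclohex-2-ene-1-carboxylate (C6–OH β)
Conditions: PhCH2PBu3Br (2.2 equiv), KN(SiMe3)2 (2.2 equiv), THF, 0 °C; then 9, −78 °C to rt
Reagents that add atoms: benzyltributylphosphonium bromide, CCCC[P+](CCCC)(CCCC)Cc1ccccc1.[Br-]
Why: Wittig olefination of the open hydroxy-aldehyde form of the lactol; benzylidene ylides of trialkylphosphines are E-selective, so the (E)-styryl group should result, and any Z isomer can be isomerised with a trace of iodine.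

Step 8
Reactants: 10 methyl (1R,4R,6R)-1,6-diethyl-4-hydroxy-6-[(E)-2-phenylethenyl]cyclohex-2-ene-1-carboxylate
Product: 11 methyl (1R,6R)-1,6-diethyl-4-oxo-6-[(E)-2-phenylethenyl]cyclohex-2-ene-1-carboxylate
Conditions: Dess–Martin periodinane, CH2Cl2, rt
Reagents that add atoms: none
Why: Oxidation of a secondary allylic alcohol to the enone by a hypervalent iodine reagent; no stereocentre is at risk and the styrene is inert.

Step 9
Reactants: 12 hex-1-en-3-one
Product: 13 triethyl{[(2Z)-hex-2-en-3-yl]oxy}silane
Conditions: Et3SiH, RhCl(PPh3)3 (0.5 mol%), THF, 50 °C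
Reagents that add atoms: triethylsilane, CC[SiH](CC)CC
Why: Rhodium-catalysed 1,4-hydrosilylation of a vinyl ketone puts hydrogen on the terminal carbon and silicon on oxygen, giving the enol ether of hexan-3-one on the ethyl side only.

Step 10
Reactants: 11 methyl (1R,6R)-1,6-diethyl-4-oxo-6-[(E)-2-phenylethenyl]cyclohex-2-ene-1-carboxylate; 13 triethyl{[(2Z)-hex-2-en-3-yl]oxy}silane
Product: 14 methyl 1,6-diethyl-2-(3-oxohexan-2-yl)-6-[(E)-2-phenylethenyl]-4-[(triethylsilyl)oxy]cyclohex-3-ene-1-carboxylate (side chain on C4 α, cis to both ethyl groups; C5=C6 enol ether)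
Conditions: Ph3CSbCl6 (5 mol%), CH2Cl2, −78 °C; pyridine quench, non-aqueous work-up
Reagents that add atoms: none
Why: Mukaiyama–Michael addition under trityl-cation catalysis with silyl transfer, so the ring enolate is kept as the C5=C6 triethylsilyl enol ether; the nucleophile is expected to enter C4 axially and anti to the C9 ester, which as the smaller and electron-withdrawing group should take the pseudoaxial position, placing the side chain α; C3 forms as a mixture that is corrected in step 12.

Step 11
Reactants: 14 methyl 1,6-diethyl-2-(3-oxohexan-2-yl)-6-[(E)-2-phenylethenyl]-4-[(triethylsilyl)oxy]cyclohex-3-ene-1-carboxylate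
Product: 16 methyl 1,6-diethyl-6-[(E)-2-phenylethenyl]-2-{(3Z)-3-[(triethylsilyl)oxy]hex-3-en-2-yl}-4-[(triethylsilyl)oxy]cyclohex-3-ene-1-carboxylate, via lithium enolate 15 (not isolated)
Conditions: lithium diisopropylamide (1.1 equiv), THF, −78 °C; then Et3SiCl, −78 °C to 0 °C; pentane, filtration
Reagents that add atoms: chlorotriethylsilane, CC[Si](Cl)(CC)CC
Why: Kinetic deprotonation of the side-chain ketone at the C1 methylene rather than the branched C3 methine, followed by O-silylation; the ring enol ether and the ester without α-hydrogen are inert to the amide base.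

Step 12
Reactants: 16 methyl 1,6-diethyl-6-[(E)-2-phenylethenyl]-2-{(3Z)-3-[(triethylsilyl)oxy]hex-3-en-2-yl}-4-[(triethylsilyl)oxy]cyclohex-3-ene-1-carboxylate
Product: 18 methyl 1,4,5-triethyl-3-methyl-2,7-dioxo-5-[(E)-2-phenylethenyl]octahydro-1H-indene-4-carboxylate (trans-fused; C1–Et α, C3–Me β, C4–H β, C5–H α), via kinetic diketone mixture 17 (not isolated)
Conditions: reticulated vitreous carbon anode, Pt cathode, undivided cell, constant current (about 2.1 F/mol), LiClO4 (0.1 M), 2,6-lutidine, CH2Cl2/MeOH (4:1), rt; then K2CO3, MeOH, rt
Reagents that add atoms: none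
Why: One-electron oxidation of one of the two trisubstituted silyl enol ethers at the carbon anode should give a radical cation whose carbon terminus is attacked by the other enol ether, forming C1–C5; a second electron transfer and loss of both triethylsilyl groups to methanol give the 1,4-diketone 17, while hydrogen is evolved at the cathode. The closest known reaction type is the anodic or one-electron chemical intramolecular coupling of two enol ether or silyl enol ether units to 1,4-dicarbonyl compounds. Ring A closes in a 5-exo-trig mode (the C5=C6 bond is exocyclic to the new ring), and because the tether leaves C4 on the α face the first-formed fusion should be cis. The new centres C1 and C5, and the carried C3, all lie α to a carbonyl in 17 and are set under thermodynamic control in the K2CO3/MeOH stage relative to the fixed C4, which should lead to the trans ring fusion with all four ring-A substituents alternating. The step needs site selectivity, which the two regiodefined enol ethers secure since only C1 and C5 carry enol ether carbons, and chemoselectivity over the styrene, which is harder to oxidise than either enol ether. 2,6-Lutidine buffers the acid formed so that the enol ethers are not solvolysed before they are oxidised.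

Step 13
Reactants: 18 methyl 1,4,5-triethyl-3-methyl-2,7-dioxo-5-[(E)-2-phenylethenyl]octahydro-1H-indene-4-carboxylate
Product: 20 methyl 1,4,5-triethyl-3-methyl-2-oxo-5-[(E)-2-phenylethenyl]-7-{[(trifluoromethyl)sulfonyl]oxy}-2,3,3a,4,5,7a-hexahydro-1H-indene-4-carboxylate (C6=C7 enol triflate), via potassium enolate 19 (not isolated)
Conditions: KN(SiMe3)2 (1.05 equiv), THF, −78 °C; then PhNTf2, −78 °C to −20 °C
Reagents that add atoms: N-phenylbis(trifluoromethanesulfonimide), O=S(=O)(N(c1ccccc1)S(=O)(=O)C(F)(F)F)C(F)(F)F
Why: Kinetic enolisation with a hindered amide base should take the only α-methylene (C7) in preference to the α-methines C1, C3 and C5, and O-sulfonylation gives the vinyl triflate; C5 is no longer epimerisable after this step.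

Step 14
Reactants: 20 methyl 1,4,5-triethyl-3-methyl-2-oxo-5-[(E)-2-phenylethenyl]-7-{[(trifluoromethyl)sulfonyl]oxy}-2,3,3a,4,5,7a-hexahydro-1H-indene-4-carboxylate
Product: 21 methyl 1,4,5-triethyl-3,7-dimethyl-2-oxo-5-[(E)-2-phenylethenyl]-2,3,3a,4,5,7a-hexahydro-1H-indene-4-carboxylate
Conditions: MeZnCl (2 equiv), Pd(PPh3)4 (5 mol%), THF, 50 °C
Reagents that add atoms: methylzinc chloride, C[Zn]Cl
Why: Negishi coupling (oxidative addition of zerovalent palladium to the vinyl triflate, transmetalation from methylzinc, reductive elimination); the organozinc reagent leaves the ketone and the ester untouched.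

Step 15
Reactants: 21 methyl 1,4,5-triethyl-3,7-dimethyl-2-oxo-5-[(E)-2-phenylethenyl]-2,3,3a,4,5,7a-hexahydro-1H-indene-4-carboxylate
Product: 22 1,4,5-triethyl-3,7-dimethyl-2-oxo-5-[(E)-2-phenylethenyl]-2,3,3a,4,5,7a-hexahydro-1H-indene-4-carboxylic acid (CNP0302656.1)
Conditions: EtSNa (5 equiv), DMF, 90 °C; then 1 M HCl
Reagents that add atoms: none
Why: SN2 dealkylation of a methyl ester by thiolate at the methyl carbon, used because attack at the acyl carbon between two quaternary neighbours is blocked; C1 and C3 are already in their thermodynamic configuration and the alkenes are not affected.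

## Compound list

1 | hex-3-yne | CCC#CCC | starting material
2 | (Z)-2,3-diethylbut-2-enedioic acid (2,3-diethylmaleic acid) | OC(=O)/C(CC)=C(/CC)C(=O)O | intermediate
3 | 2,3-diethylmaleic anhydride (3,4-diethylfuran-2,5-dione) | CCC1=C(CC)C(=O)OC1=O | intermediate
4 | buta-1,3-diene | C=CC=C | starting material
5 | cis-3a,7a-diethyl-3a,4,7,7a-tetrahydro-2-benzofuran-1,3-dione (meso) | C1C=CC[C@@]2(CC)[C@]1(CC)C(=O)OC2=O | intermediate
6 | (1S,2R)-1,2-diethyl-2-(methoxycarbonyl)cyclohex-4-ene-1-carboxylic acid | C1C=CC[C@@](C(=O)O)(CC)[C@]1(CC)C(=O)OC | intermediate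
7 | methyl 1,2-diethyl-4-iodo-7-oxo-6-oxabicyclo[3.2.1]octane-2-carboxylate (C6–O β, C5–I α, ester β) | C1[C@@H](I)[C@H]2C[C@@](C(=O)O2)(CC)[C@]1(CC)C(=O)OC | intermediate
8 | methyl 1,2-diethyl-7-oxo-6-oxabicyclo[3.2.1]oct-3-ene-2-carboxylate (C4=C5, C6–O β) | C1=C[C@H]2C[C@@](C(=O)O2)(CC)[C@]1(CC)C(=O)OC | intermediate
9 | methyl 1,2-diethyl-7-hydroxy-6-oxabicyclo[3.2.1]oct-3-ene-2-carboxylate (lactol, anomer mixture) | C1=C[C@H]2C[C@@](C(O)O2)(CC)[C@]1(CC)C(=O)OC | intermediate
10 | methyl (1R,4R,6R)-1,6-diethyl-4-hydroxy-6-[(E)-2-phenylethenyl]cyclohex-2-ene-1-carboxylate | C1=C[C@H](O)C[C@@](/C=C/c2ccccc2)(CC)[C@]1(CC)C(=O)OC | intermediate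
11 | methyl (1R,6R)-1,6-diethyl-4-oxo-6-[(E)-2-phenylethenyl]cyclohex-2-ene-1-carboxylate | C1=CC(=O)C[C@@](/C=C/c2ccccc2)(CC)[C@]1(CC)C(=O)OC | intermediate
12 | hex-1-en-3-one | CCCC(=O)C=C | starting material
13 | triethyl{[(2Z)-hex-2-en-3-yl]oxy}silane | C/C=C(\O[Si](CC)(CC)CC)CCC | intermediate
14 | methyl 1,6-diethyl-2-(3-oxohexan-2-yl)-6-[(E)-2-phenylethenyl]-4-[(triethylsilyl)oxy]cyclohex-3-ene-1-carboxylate (C4 side chain α; C3 epimer drawn as in 22, both epimers carried) | CCCC(=O)[C@@H](C)[C@H]1C=C(O[Si](CC)(CC)CC)C[C@@](/C=C/c2ccccc2)(CC)[C@]1(CC)C(=O)OC | intermediate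
15 | lithium enolate of 14 at C1=C2 | [Li+].CC/C=C(\[O-])[C@@H](C)[C@H]1C=C(O[Si](CC)(CC)CC)C[C@@](/C=C/c2ccccc2)(CC)[C@]1(CC)C(=O)OC | intermediate
16 | methyl 1,6-diethyl-6-[(E)-2-phenylethenyl]-2-{(3Z)-3-[(triethylsilyl)oxy]hex-3-en-2-yl}-4-[(triethylsilyl)oxy]cyclohex-3-ene-1-carboxylate (C4 side chain α; one C3 epimer and one C1=C2 geometry drawn) | CC/C=C(\O[Si](CC)(CC)CC)[C@@H](C)[C@H]1C=C(O[Si](CC)(CC)CC)C[C@@](/C=C/c2ccccc2)(CC)[C@]1(CC)C(=O)OC | intermediate
17 | methyl 1,4,5-triethyl-3-methyl-2,7-dioxo-5-[(E)-2-phenylethenyl]octahydro-1H-indene-4-carboxylate, kinetic mixture (C1, C3 and C5 not yet settled; C4, C8, C9 as in 18) | CCC1C(=O)C(C)[C@H]2C1C(=O)C[C@@](/C=C/c1ccccc1)(CC)[C@]2(CC)C(=O)OC | intermediate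
18 | methyl 1,4,5-triethyl-3-methyl-2,7-dioxo-5-[(E)-2-phenylethenyl]octahydro-1H-indene-4-carboxylate (trans-fused; C1–Et α, C3–Me β, C4–H β, C5–H α) | CC[C@@H]1C(=O)[C@@H](C)[C@H]2[C@H]1C(=O)C[C@@](/C=C/c1ccccc1)(CC)[C@]2(CC)C(=O)OC | intermediate
19 | potassium C6=C7 enolate of 18 | [K+].CC[C@@H]1C(=O)[C@@H](C)[C@H]2[C@H]1C([O-])=C[C@@](/C=C/c1ccccc1)(CC)[C@]2(CC)C(=O)OC | intermediate
20 | methyl 1,4,5-triethyl-3-methyl-2-oxo-5-[(E)-2-phenylethenyl]-7-{[(trifluoromethyl)sulfonyl]oxy}-2,3,3a,4,5,7a-hexahydro-1H-indene-4-carboxylate (configuration as in 18) | CC[C@@H]1C(=O)[C@@H](C)[C@H]2[C@H]1C(OS(=O)(=O)C(F)(F)F)=C[C@@](/C=C/c1ccccc1)(CC)[C@]2(CC)C(=O)OC | intermediate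
21 | methyl 1,4,5-triethyl-3,7-dimethyl-2-oxo-5-[(E)-2-phenylethenyl]-2,3,3a,4,5,7a-hexahydro-1H-indene-4-carboxylate (configuration as in 22) | CC[C@@H]1C(=O)[C@@H](C)[C@H]2[C@H]1C(C)=C[C@@](/C=C/c1ccccc1)(CC)[C@]2(CC)C(=O)OC | intermediate
22 | 1,4,5-triethyl-3,7-dimethyl-2-oxo-5-[(E)-2-phenylethenyl]-2,3,3a,4,5,7a-hexahydro-1H-indene-4-carboxylic acid, CNP0302656.1 (trans-fused; C1–Et α, C3–Me β, C4–H β, C5–H α, C8–styryl β, C9–CO2H β, both ring-B ethyl groups α) | CC[C@@H]1C(=O)[C@@H](C)[C@H]2[C@H]1C(C)=C[C@@](/C=C/c1ccccc1)(CC)[C@]2(CC)C(=O)O | target

## Step count and least certain steps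

Total step count: 15. Longest linear sequence: 14 steps (1 to 22 through steps 1–8 and 10–15); step 9 is a one-step side branch.

**Step 12 (key step).** The ring closure joins two substituted carbons beside the C9 quaternary centre. Loss of a silyl group to methanol, or capture of the radical cation by methanol, may outrun C1–C5 bond formation and return the open 1,5-diketone or α-methoxy ketones. The base stage may also stop short of the trans-fused isomer if the thermodynamic preference is small. Fallback: the fallback sets out from 16 and replaces the radical-cation route by oxidative coupling of a preformed bis-enolate. Both silyl groups of 16 are cleaved with MeLi (2 equiv, THF) to the regiodefined dilithium bis-enolate F1, which is oxidised with Fe(acac)3 in an intramolecular enolate coupling to 17. Equilibration with K2CO3 in MeOH brings the material back to the route at 18.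

**Step 10.** The nucleophile may show poor or reversed facial selectivity at C4, because the enone can react through two half-chair forms (ester pseudoaxial with attack from α, or styryl axial with attack from β). Addition next to a quaternary carbon may also be slow. Fallback: the fallback sets out from the step-10 product mixture, that is 14 together with its C4 epimer F2, and turns the same facial bias to advantage. Saegusa–Ito oxidation with Pd(OAc)2 in MeCN removes the C4 stereocentre and gives the C4-substituted enone F3. A 1,4-hydrosilylation (Et3SiH, RhCl(PPh3)3) then delivers hydride, instead of carbon, to C4. If the β face is the accessible one, hydride enters there and leaves the side chain α. The ring enol ether is regenerated with the same regiochemistry and the sequence comes back to the route at 14.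

**Step 3.** Methanolysis of an anhydride flanked by two quaternary carbons may be slow at the low temperature that selectivity needs. The hemiester can also re-close to the meso anhydride and reopen unselectively, which erodes the enantiomeric purity. Fallback: the fallback sets out from 5 and uses classical resolution. NaOMe in MeOH opens 5 to the racemic hemiester F4. Its salt with 1-phenylethylamine (whichever enantiomer gives the less soluble salt with 6), the diastereomeric salt F5, is crystallised to purity. Acidification comes back to the route at 6.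

**Step 13.** Enolisation may not stay at C7. Proton transfer to the cyclopentanone enolates (C1, C3) or to C5 would give regioisomeric or double triflates. Fallback: the fallback sets out from 14 and keeps the C2 carbonyl masked from the moment ring A is closed. The C1 potassium enolate of 14 (KN(SiMe3)2, THF/DMPU) is O-methylated with Me2SO4 to the mixed methyl/triethylsilyl bis(enol ether) F6. Anodic coupling of F6 under the conditions of step 12 traps the methyl oxocarbenium ion with methanol. After K2CO3/MeOH this gives the trans-fused C6 ketone with C2 as its dimethyl ketal F7, which now has a single carbonyl. Triflation as in step 13 gives enol triflate ketal F8, and methylation as in step 14 gives methylated ketal F9. Mild aqueous acid releases the C2 ketone, and K2CO3 in MeOH settles C1 and C3, coming back to the route at 21.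

## Further compounds

F1 | step 12 | dilithium bis-enolate from 16 (C1=C2 and C5=C6 enolates) | [Li+].[Li+].CC/C=C(\[O-])[C@@H](C)[C@H]1C=C([O-])C[C@@](/C=C/c2ccccc2)(CC)[C@]1(CC)C(=O)OC
F2 | step 10 | C4 epimer of 14 (side chain on the β face; C3 unassigned) | CCCC(=O)C(C)[C@@H]1C=C(O[Si](CC)(CC)CC)C[C@@](/C=C/c2ccccc2)(CC)[C@]1(CC)C(=O)OC
F3 | step 10 | methyl 1,6-diethyl-4-oxo-2-(3-oxohexan-2-yl)-6-[(E)-2-phenylethenyl]cyclohex-2-ene-1-carboxylate (C4-substituted enone; C3 unassigned) | CCCC(=O)C(C)C1=CC(=O)C[C@@](/C=C/c2ccccc2)(CC)[C@]1(CC)C(=O)OC
F4 | step 3 | racemic cis-1,2-diethyl-2-(methoxycarbonyl)cyclohex-4-ene-1-carboxylic acid (6 and its enantiomer) | C1C=CC[C@@](C(=O)O)(CC)[C@]1(CC)C(=O)OC.C1C=CC[C@](C(=O)O)(CC)[C@@]1(CC)C(=O)OC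
F5 | step 3 | 1-phenylethylammonium salt of 6 (the amine, a single enantiomer, is drawn without its configuration) | C1C=CC[C@@](C(=O)[O-])(CC)[C@]1(CC)C(=O)OC.CC([NH3+])c1ccccc1
F6 | step 13 | methyl 1,6-diethyl-2-[(3Z)-3-methoxyhex-3-en-2-yl]-6-[(E)-2-phenylethenyl]-4-[(triethylsilyl)oxy]cyclohex-3-ene-1-carboxylate | CC/C=C(\OC)[C@@H](C)[C@H]1C=C(O[Si](CC)(CC)CC)C[C@@](/C=C/c2ccccc2)(CC)[C@]1(CC)C(=O)OC
F7 | step 13 | methyl 1,4,5-triethyl-2,2-dimethoxy-3-methyl-7-oxo-5-[(E)-2-phenylethenyl]octahydro-1H-indene-4-carboxylate (trans-fused; C1 and C3 unassigned) | CCC1C(OC)(OC)C(C)[C@H]2[C@H]1C(=O)C[C@@](/C=C/c1ccccc1)(CC)[C@]2(CC)C(=O)OC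
F8 | step 13 | methyl 1,4,5-triethyl-2,2-dimethoxy-3-methyl-5-[(E)-2-phenylethenyl]-7-{[(trifluoromethyl)sulfonyl]oxy}-2,3,3a,4,5,7a-hexahydro-1H-indene-4-carboxylate | CCC1C(OC)(OC)C(C)[C@H]2[C@H]1C(OS(=O)(=O)C(F)(F)F)=C[C@@](/C=C/c1ccccc1)(CC)[C@]2(CC)C(=O)OC
F9 | step 13 | methyl 1,4,5-triethyl-2,2-dimethoxy-3,7-dimethyl-5-[(E)-2-phenylethenyl]-2,3,3a,4,5,7a-hexahydro-1H-indene-4-carboxylate | CCC1C(OC)(OC)C(C)[C@H]2[C@H]1C(C)=C[C@@](/C=C/c1ccccc1)(CC)[C@]2(CC)C(=O)OC
A1 | alternative 1 | bicyclic enone with C3=C4 alkene, tert-butyl ester and silyloxyethyl arm | CC[C@@H]1C(=O)C(C)=C2[C@H]1C(C)=C[C@@](CCO[Si](C)(C)C(C)(C)C)(CC)[C@]2(CC)C(=O)OC(C)(C)C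
A2 | alternative 1 | dienyne precursor: tert-butyl 2,3-diethyl-3-[2-(tert-butyldimethylsilyloxy)ethyl]-5-methyl-2-(prop-1-ynyl)nona-4,6-dienoate (4Z,6E) | CC/C=C/C(C)=C\[C@@](CCO[Si](C)(C)C(C)(C)C)(CC)[C@](C#CC)(CC)C(=O)OC(C)(C)C
A3 | alternative 2 | cycloadduct: ring-B silyl enol ether with the anhydride across C8 and C9 and ring A as its dioxolane | CC[C@H]1C2(OCCO2)[C@@H](C)[C@H]3C1=C(O[Si](C)(C)C(C)(C)C)C[C@]4(CC)C(=O)OC(=O)[C@]34CC
A4 | alternative 2 | ring-A siloxydiene: dioxolane-protected 2-ethyl-5-methylcyclopent-3-enone bearing a 1-(tert-butyldimethylsilyloxy)vinyl group at C5 | CC[C@H]1C2(OCCO2)[C@@H](C)C=C1C(=C)O[Si](C)(C)C(C)(C)C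
A5 | alternative 3 | ring-expanded hydrindane C6 ketone with C8 methyl ester and C9 tert-butyl ester | CC[C@@H]1C2(OCCO2)[C@@H](C)[C@H]3[C@@H]1C(=O)C[C@H](C(=O)OC)[C@]3(CC)C(=O)OC(C)(C)C
A6 | alternative 3 | bromomethyl β-keto ester on the cis-fused bicyclo[3.3.0]octane (C8 unassigned) | CC[C@@H]1C2(OCCO2)[C@@H](C)[C@H]3[C@@H]1C(=O)C(CBr)(C(=O)OC)[C@]3(CC)C(=O)OC(C)(C)C
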